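**Strategy.** The oxane hemiketal (O1, C2 hemiketal carbon, C3 CHBr, C4, C5 bearing the side chain, C6) is read as the hydrate of a 5-bromo-6-methyl-3,4-dihydro-2H-pyran. Its O1–C2=C3 unit is the enolate of an acetoacetate, and C4 and C6 are two CH2 arms on C5, a 1,3-bis-electrophile. The key step is a formal [3+3] annulation: the keto ester enolate is alkylated at carbon by an iodomethyl arm (C3–C4) and then at oxygen by a chloromethyl arm (C6–O1) of a bis-electrophile carrying the complete side chain. C5 and the chlorine-bearing carbon come from a butyrolactone template. Bromodecarboxylation and hydration then set C3 and C2 in one event.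

Key step: step 9

Remark: 4-(hydroxymethyl)furan-2(5H)-one (1) is taken as a catalogue compound (otherwise one Wittig/lactonization step from 1,3-dihydroxyacetone dimer and ethyl (triphenylphosphoranylidene)acetate); C7 denotes the chlorine-bearing side-chain carbon.

**Step 1**
Reactants: 1 4-(hydroxymethyl)furan-2(5H)-one
Product: 2 (4S)-4-(hydroxymethyl)oxolan-2-one
Conditions: Ru(OAc)2(BINAP) (1 mol%, the enantiomer that delivers (4S)-2), H2 (50 atm), MeOH–CH2Cl2, 25 °C
Reagents that add atoms: none
Why: Noyori-type asymmetric hydrogenation of a β-substituted butenolide, in which the allylic hydroxyl and the lactone carbonyl bind ruthenium; addition of H2 to one face of C3=C4 should set C4 (later C5 of the target) as S, the BINAP hand being fixed on a test run since both hands are available.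

**Step 2**
Reactants: 2 (4S)-4-(hydroxymethyl)oxolan-2-one
Product: 3 (4R)-4-(chloromethyl)oxolan-2-one
Conditions: PPh3, CCl4, CH2Cl2, 40 °C
Reagents that add atoms: carbon tetrachloride, ClC(Cl)(Cl)Cl
Why: Appel reaction at the primary alcohol under neutral conditions, which should avoid the acyl migration that would racemize 2; the stereocentre is untouched and the descriptor changes only through CIP priorities.

**Step 3**
Reactants: 3 (4R)-4-(chloromethyl)oxolan-2-one
Product: 5 (4R)-3-chloro-4-(chloromethyl)oxolan-2-one as a mixture of C3 epimers, via silyl ketene acetal 4 (not isolated)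
Conditions: LiN(SiMe3)2, Me3SiCl, THF, −78 °C; then NCS, −78 to 0 °C
Reagents that add atoms: N-chlorosuccinimide, O=C1CCC(=O)N1Cl
Why: Electrophilic chlorination of a silyl ketene acetal; trapping the lithium enolate at once as 4 should prevent both 3-exo-tet displacement of the γ-chloride and polychlorination, and the C3 configuration is irrelevant because it is planarized again in step 4.

**Step 4**
Reactants: 5 (4R)-3-chloro-4-(chloromethyl)oxolan-2-one
Product: 7 (3S,4R)-3-chloro-4-(chloromethyl)-3-methyloxolan-2-one, via lithium enolate 6 (not isolated)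
Conditions: LiN(SiMe3)2, THF–DMPU, −78 °C; then MeI, −78 to −40 °C
Reagents that add atoms: iodomethane, CI
Why: Alkylation of an α-chloro lactone enolate; MeI should approach 6 on the face anti to the C4 chloromethyl group, so that methyl ends trans and chlorine cis to CH2Cl (the C7/C5 relationship of the target), while the low temperature and the poor leaving-group quality of the primary chloride should hold back cyclopropane closure.

**Step 5**
Reactants: 7 (3S,4R)-3-chloro-4-(chloromethyl)-3-methyloxolan-2-one
Product: 8 (3S,4R)-3-chloro-4-(chloromethyl)-3-methyloxolan-2-ol (anomers)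
Conditions: iBu2AlH (1.1 equiv), CH2Cl2, −78 °C; aq. KNaC4H4O6
Reagents that add atoms: none
Why: Partial reduction of a lactone with iBu2AlH; the tetrahedral aluminium alkoxide is stable at −78 °C and gives the lactol only on work-up, and neither C–Cl bond is touched.

**Step 6**
Reactants: 8 (3S,4R)-3-chloro-4-(chloromethyl)-3-methyloxolan-2-ol
Product: 9 (2R,3S,4E)-5-bromo-3-chloro-2-(chloromethyl)-3-methylpent-4-en-1-ol
Conditions: CrBr2 (8 equiv), CHBr3 (3 equiv), THF, 0 to 50 °C
Reagents that add atoms: bromoform, BrC(Br)Br
Why: Takai–Utimoto olefination on the open hydroxy aldehyde form of the lactol, which should give the E-bromoalkene (CrBr2 instead of CrCl2 avoids halogen exchange); the lactone CH2O arm is released as the free alcohol, so the two arms on C5 stay differentiated (CH2OH, later C4; CH2Cl, later C6).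

**Step 7**
Reactants: 9 (2R,3S,4E)-5-bromo-3-chloro-2-(chloromethyl)-3-methylpent-4-en-1-ol
Product: 10 (1E,3R,4R)-1-bromo-3-chloro-4-(chloromethyl)-5-iodo-3-methylpent-1-ene
Conditions: I2, PPh3, imidazole, CH2Cl2, 0 °C
Reagents that add atoms: iodine, II
Why: Appel-type iodination; SN2 displacement of the oxyphosphonium group at the primary carbon under neutral conditions should leave the tertiary allylic chloride, the primary chloride and both stereocentres untouched (the C3 descriptor changes only through CIP priorities).

**Step 8**
Reactants: 11 2,2,6-trimethyl-4H-1,3-dioxin-4-one; 12 2-(trimethylsilyl)ethanol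
Product: 13 2-(trimethylsilyl)ethyl 3-oxobutanoate
Conditions: xylene, 135 °C, acetone distilled off
Reagents that add atoms: none
Why: Thermal retro-[4+2] cleavage of the dioxinone gives acetylketene, which the alcohol captures (acetoacetylation).

**Step 9**
Reactants: 10 (1E,3R,4R)-1-bromo-3-chloro-4-(chloromethyl)-5-iodo-3-methylpent-1-ene; 13 2-(trimethylsilyl)ethyl 3-oxobutanoate
Product: 15 2-(trimethylsilyl)ethyl (3R)-3-[(2S,3E)-4-bromo-2-chlorobut-3-en-2-yl]-6-methyl-3,4-dihydro-2H-pyran-5-carboxylate, via chloro keto ester 14 (not isolated)
Conditions: Cs2CO3 (3 equiv), 13 (2.5 equiv), DMF, 25 °C, then 60 °C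
Reagents that add atoms: none
Why: The caesium enolate of 13 should attack the primary iodide of 10 at carbon in an SN2 step (C3–C4 bond), and the still enolizable product 14 is deprotonated again so that its ketone-derived enolate oxygen displaces the chloride of the second arm (C6–O1 bond), the iodide set free in the first step acting as Finkelstein catalyst. The closest known reaction type is the one-pot C,O-dialkylation of acetoacetic esters with 1-bromo-3-chloropropane to 6-methyl-3,4-dihydro-2H-pyran-5-carboxylates. The dihydropyran ring closes in the 6-exo-tet mode by O-alkylation, the alternative C-alkylation being a disfavoured 4-exo-tet cyclobutane closure. No new stereocentre is formed; the C5 configuration is defined only by which CH2 arm becomes C-bound and which O-bound, and this is controlled by the reactivity gap between iodide and chloride toward the soft carbon nucleophile. The step needs C- before O-alkylation, no halide exchange on 10 before the first alkylation and survival of the tertiary allylic chloride; iodide as first leaving group, excess 13 against double alkylation and a carbonate base too weak for E2 should secure this.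

**Step 10**
Reactants: 15 the dihydropyran ester from step 9
Product: 16 (3R)-3-[(2S,3E)-4-bromo-2-chlorobut-3-en-2-yl]-6-methyl-3,4-dihydro-2H-pyran-5-carboxylic acid
Conditions: Bu4NF, THF, 0 °C to rt; aq. NaHSO4
Reagents that add atoms: none
Why: Fluoride-induced fragmentation of the 2-(trimethylsilyl)ethyl ester (attack at silicon, loss of ethene) should unmask the vinylogous carbonic acid without aqueous base or strong acid, which would endanger the tertiary allylic chloride.

**Step 11**
Reactants: 16 the dihydropyran carboxylic acid from step 10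
Product: 18 (2R,3S,5R)-3-bromo-5-[(2S,3E)-4-bromo-2-chlorobut-3-en-2-yl]-2-methyloxan-2-ol, via bromo enol ether 17 (not isolated)
Conditions: NBS (1.05 equiv), Et3N (0.1 equiv), CH2Cl2, 0 °C; then THF, 1 M aq. H2SO4, 0 °C to rt
Reagents that add atoms: N-bromosuccinimide, O=C1CCC(=O)N1Br; water, O
Why: Hunsdiecker-type halodecarboxylation followed by acid-catalysed enol ether hydration; NBS should brominate the nucleophilic α-carbon of the β-alkoxyacrylate with loss of CO2 to give 17, and axial protonation at C3 in the half-chair that keeps the C5 side chain pseudo-equatorial (H axial, Br equatorial, 3S) plus axial addition of water to the oxocarbenium ion (anomeric OH, 2R) should give 18, which is also the thermodynamically preferred isomer.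

**Compound list**
1 | 4-(hydroxymethyl)furan-2(5H)-one | O=C1C=C(CO)CO1 | starting material
2 | (4S)-4-(hydroxymethyl)oxolan-2-one | O=C1C[C@@H](CO)CO1 | intermediate
3 | (4R)-4-(chloromethyl)oxolan-2-one | O=C1C[C@@H](CCl)CO1 | intermediate
4 | (3R)-3-(chloromethyl)-5-[(trimethylsilyl)oxy]-2,3-dihydrofuran, silyl ketene acetal, not isolated | C[Si](C)(C)OC1=C[C@@H](CCl)CO1 | intermediate
5 | (4R)-3-chloro-4-(chloromethyl)oxolan-2-one, mixture of C3 epimers | ClC1C(=O)OC[C@@H]1CCl | intermediate
6 | lithium (4R)-3-chloro-4-(chloromethyl)-4,5-dihydrofuran-2-olate, not isolated | [Li+].[O-]C1=C(Cl)[C@@H](CCl)CO1 | intermediate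
7 | (3S,4R)-3-chloro-4-(chloromethyl)-3-methyloxolan-2-one | C[C@@]1(Cl)C(=O)OC[C@@H]1CCl | intermediate
8 | (3S,4R)-3-chloro-4-(chloromethyl)-3-methyloxolan-2-ol, anomers | C[C@@]1(Cl)C(O)OC[C@@H]1CCl | intermediate
9 | (2R,3S,4E)-5-bromo-3-chloro-2-(chloromethyl)-3-methylpent-4-en-1-ol | C[C@@](Cl)(/C=C/Br)[C@H](CO)CCl | intermediate
10 | (1E,3R,4R)-1-bromo-3-chloro-4-(chloromethyl)-5-iodo-3-methylpent-1-ene | C[C@@](Cl)(/C=C/Br)[C@H](CI)CCl | intermediate
11 | 2,2,6-trimethyl-4H-1,3-dioxin-4-one | CC1=CC(=O)OC(C)(C)O1 | starting material
12 | 2-(trimethylsilyl)ethanol | C[Si](C)(C)CCO | starting material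
13 | 2-(trimethylsilyl)ethyl 3-oxobutanoate | CC(=O)CC(=O)OCC[Si](C)(C)C | intermediate
14 | 2-(trimethylsilyl)ethyl (4R,5S,6E)-2-acetyl-7-bromo-5-chloro-4-(chloromethyl)-5-methylhept-6-enoate, C2 epimers, not isolated | C[C@@](Cl)(/C=C/Br)[C@H](CC(C(C)=O)C(=O)OCC[Si](C)(C)C)CCl | intermediate
15 | 2-(trimethylsilyl)ethyl (3R)-3-[(2S,3E)-4-bromo-2-chlorobut-3-en-2-yl]-6-methyl-3,4-dihydro-2H-pyran-5-carboxylate | C[C@@](Cl)(/C=C/Br)[C@H]1COC(C)=C(C(=O)OCC[Si](C)(C)C)C1 | intermediate
16 | (3R)-3-[(2S,3E)-4-bromo-2-chlorobut-3-en-2-yl]-6-methyl-3,4-dihydro-2H-pyran-5-carboxylic acid | C[C@@](Cl)(/C=C/Br)[C@H]1COC(C)=C(C(=O)O)C1 | intermediate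
17 | (3R)-5-bromo-3-[(2S,3E)-4-bromo-2-chlorobut-3-en-2-yl]-6-methyl-3,4-dihydro-2H-pyran, not isolated | C[C@@](Cl)(/C=C/Br)[C@H]1COC(C)=C(Br)C1 | intermediate
18 | (2R,3S,5R)-3-bromo-5-[(2S,3E)-4-bromo-2-chlorobut-3-en-2-yl]-2-methyloxan-2-ol | C[C@@](Cl)(/C=C/Br)[C@H]1CO[C@@](C)(O)[C@@H](Br)C1 | target

**Total step count:** 11. **Longest linear sequence:** 10 steps (steps 1–7 and 9–11).

**Steps most likely to fail**

1. Step 9 (annulation). Both SN2 displacements occur at β-branched primary carbons and may be slow. During that time halide exchange on 10 or a first-step O-alkylation could erode the differentiation of the two arms (and with it the C5 configuration), and base-induced loss of HCl from the tertiary allylic chloride could compete at 60 °C. Fallback: the two bond formations are uncoupled. It sets out from 10 and 13: the sodium enolate of 13 (NaH, THF–DMPU, 25 °C) is alkylated by 10, and chloro keto ester 14 is isolated and purified. The ring is then closed in a separate intramolecular O-alkylation (K2CO3, NaI, butanone, 70 °C), which comes back to the route at 15. No new compound is needed.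

2. Step 6 (olefination of the lactol). The hindered lactol may stay closed, so that the gem-dichromium reagent decays before it meets the aldehyde, and divalent chromium may slowly reduce the α-chloro carbonyl unit. Fallback: an open-chain aldehyde that cannot close is used. It sets out from lactone 7. Aminolysis with MeNH(OMe)·HCl/AlMe3 gives the hydroxy Weinreb amide F1. Silylation (Et3SiCl, imidazole) gives the triethylsilyl ether F2. iBu2AlH at −78 °C gives the aldehyde F3. Takai–Utimoto olefination of F3 gives the silyl-protected bromoalkene F4. PPTS in MeOH removes the silyl group and comes back to the route at 9.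

3. Step 11 (bromodecarboxylation and hydration). Protonation of the bromine-deactivated enol ether 17 may be slow, and prolonged exposure to aqueous acid may ionize the tertiary allylic chloride; excess NBS may also over-brominate. Fallback: the order of decarboxylation and bromination is reversed. It sets out from acid 16. Dilute aqueous H2SO4 in THF hydrates the much more basic β-alkoxyacrylate, and the β-keto acid so formed loses CO2 to give the bromine-free hemiketal F5. Bromination of F5 with pyridinium tribromide in AcOH through the endocyclic enol ether, left to equilibrate with the HBr formed, comes back to the route at 18 as the equatorial (thermodynamic) bromide.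

**Further compounds**
F0 | step 9 | none | none
F1 | step 6 | (2S,3R)-2-chloro-3-(chloromethyl)-4-hydroxy-N-methoxy-N,2-dimethylbutanamide | C[C@@](Cl)(C(=O)N(C)OC)[C@H](CO)CCl
F2 | step 6 | (2S,3R)-2-chloro-3-(chloromethyl)-N-methoxy-N,2-dimethyl-4-[(triethylsilyl)oxy]butanamide | C[C@@](Cl)(C(=O)N(C)OC)[C@H](CO[Si](CC)(CC)CC)CCl
F3 | step 6 | (2S,3R)-2-chloro-3-(chloromethyl)-2-methyl-4-[(triethylsilyl)oxy]butanal | C[C@@](Cl)(C=O)[C@H](CO[Si](CC)(CC)CC)CCl
F4 | step 6 | {[(2R,3S,4E)-5-bromo-3-chloro-2-(chloromethyl)-3-methylpent-4-en-1-yl]oxy}triethylsilane | C[C@@](Cl)(/C=C/Br)[C@H](CO[Si](CC)(CC)CC)CCl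
F5 | step 11 | (5R)-5-[(2S,3E)-4-bromo-2-chlorobut-3-en-2-yl]-2-methyloxan-2-ol, anomers | C[C@@](Cl)(/C=C/Br)[C@H]1COC(C)(O)CC1
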